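Ring B of the naphthazarin is read as a furan: it carries oxygen at C1 and C4, the chiral side chain at C2 and hydrogen at C3, the pattern of a 3-substituted furan fused across C4a–C8a, while the 5,8-dioxygenated ring A is a symmetric aryne. One aryne–furan Diels–Alder reaction therefore forms C1–C8a and C4–C4a and closes ring B with the complete (S)-configured tiglate side chain already in place; the symmetry of the aryne removes any regiochemical question. The precursors are an ortho-silylaryl triflate with two MOM ethers and the (S)-3-furyl carbinol tiglate. Ring opening, one oxidation para to the new hydroxyl and acetal cleavage finish the synthesis.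

Key step: step 9

Remark (chemistry): (−)-Ipc2B(allyl), the reagent of the (+)-α-pinene series, is taken as the bought pentane solution and is assumed to attack 3-furaldehyde on the Si face, as it does other aromatic aldehydes. C1′ then keeps one spatial arrangement and the descriptor S from 2 to 26, because the ring carbon always outranks the side-chain CH2.

Remark (chemistry): the cycloaddition creates the bridgehead centres C1 and C4 without facial control, so 21 is a pair of bridgehead epimers, (1S,4R) and (1R,4S). The pair is carried on as one material because step 10 destroys both centres, and the structure drawn for 21 is the (1S,4R) epimer. The same holds for the cycloadducts F2 and F10 of the fallbacks.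

Design choices: the carbamate on the way to 19 is the N-isopropyl type, so that its removal and the triflation run in one flask. Ring opening and oxidation are telescoped, so that the naphthol with a benzylic ester ortho to its hydroxyl is never handled. The MOM ethers sit peri to the quinone carbonyls in 25, so that the last cleavage is chelation-assisted.

**Route**

Step 1
Reactants: 1 3-furaldehyde
Product: 3 (S)-1-(furan-3-yl)but-3-en-1-ol, via borinate ester 2 (not isolated)
Conditions: (−)-Ipc2B(allyl), Et2O, −78 °C; then NaOH, H2O2, 0 °C → rt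
Reagents that add atoms: (−)-B-allyldiisopinocampheylborane, C=CCB([C@@H]1C[C@@H]2C[C@H]([C@H]1C)C2(C)C)[C@@H]1C[C@@H]2C[C@H]([C@H]1C)C2(C)C
Why: Brown asymmetric allylboration delivers the allyl group through a chair-like six-membered transition state to the Si face of the aldehyde, which sets the carbinol centre as S (furyl outranks allyl), and oxidative work-up frees the alcohol from borinate 2.

Step 2
Reactants: 3 (S)-1-(furan-3-yl)but-3-en-1-ol; 4 2-methylbut-2-ene
Product: 5 (S)-1-(furan-3-yl)-4-methylpent-3-en-1-ol
Conditions: second-generation Grubbs catalyst (H2IMes)(PCy3)Cl2Ru=CHPh (cat.), excess 4, CH2Cl2, 40 °C, sealed tube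
Reagents that add atoms: none
Why: Olefin cross-metathesis of a terminal alkene with 2-methylbut-2-ene is a standard way to the trisubstituted prenyl-type alkene, and the aromatic furan, the free hydroxyl and the stereocentre take no part.

Step 3
Reactants: 5 (S)-1-(furan-3-yl)-4-methylpent-3-en-1-ol; 6 tiglic acid
Product: 7 (S)-1-(furan-3-yl)-4-methylpent-3-enyl tiglate
Conditions: DCC, DMAP, CH2Cl2, 0 °C → rt
Reagents that add atoms: none
Why: Steglich esterification activates the acid and not the alcohol, so the C–O bond of the acid-sensitive furyl carbinol is never broken (S retained), and it avoids the ketene pathway that could deconjugate or isomerise the tiglate.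

Step 4
Reactants: 8 hydroquinone
Product: 9 1,4-bis(methoxymethoxy)benzene
Conditions: MOMCl, i-Pr2NEt, CH2Cl2, 0 °C → rt
Reagents that add atoms: chloromethyl methyl ether, COCCl
Why: Williamson-type O-alkylation of both phenols by the reactive α-chloro ether gives the bis-acetal, whose MOM groups later direct lithiation and should survive fluoride, rhodium and the oxidant.

Step 5
Reactants: 9 1,4-bis(methoxymethoxy)benzene
Product: 12 2,5-bis(methoxymethoxy)phenol, via aryllithium 10 (not isolated), via dimethyl arylboronate 11 (not isolated)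
Conditions: n-BuLi, THF, 0 °C; B(OMe)3, −78 °C → rt; H2O2, AcOH, 0 °C
Reagents that add atoms: hydrogen peroxide, OO
Why: Directed ortho-metalation next to a MOM ether (all four ring hydrogens are equivalent), borylation of the aryllithium and oxidative aryl shift from boron to oxygen give the phenol in one pot.

Step 6
Reactants: 12 2,5-bis(methoxymethoxy)phenol
Product: 13 2,5-bis(methoxymethoxy)phenyl N-isopropylcarbamate
Conditions: i-PrNCO, Et3N (cat.), CH2Cl2, rt
Reagents that add atoms: isopropyl isocyanate, CC(C)N=C=O
Why: Base-catalysed addition of the phenol to the isocyanate gives a secondary carbamate, a strong directing group that can later be removed under mild base.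

Step 7
Reactants: 13 2,5-bis(methoxymethoxy)phenyl N-isopropylcarbamate
Product: 17 3,6-bis(methoxymethoxy)-2-(trimethylsilyl)phenyl N-isopropylcarbamate, via N-silyl carbamate 14 (not isolated), via ortho-lithiated N-silyl carbamate 15 (not isolated), via N-silyl ortho-silyl carbamate 16 (not isolated)
Conditions: TBSOTf (1.05 equiv), TMEDA, Et2O, 0 °C → rt; n-BuLi, TMEDA, −78 °C; TMSCl, −78 °C → rt; pH 4 citrate buffer, 0 °C (brief)
Reagents that add atoms: chlorotrimethylsilane, C[Si](C)(C)Cl
Why: Directed ortho-metalation of the carbamate, protected in the flask as its N-silyl derivative, should occur at the one position flanked by two directing groups (carbamate and MOM ether), the silyl quench at −78 °C precedes any anionic Fries shift, and the N–Si bond is hydrolysed on mild work-up that spares the acetals.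

Step 8
Reactants: 17 3,6-bis(methoxymethoxy)-2-(trimethylsilyl)phenyl N-isopropylcarbamate
Product: 19 3,6-bis(methoxymethoxy)-2-(trimethylsilyl)phenyl trifluoromethanesulfonate, via ortho-silyl phenol 18 (not isolated)
Conditions: Et2NH, DBU, MeCN, 40 °C; then PhNTf2, rt
Reagents that add atoms: N-phenylbis(trifluoromethanesulfonimide), O=S(=O)(N(c1ccccc1)S(=O)(=O)C(F)(F)F)C(F)(F)F
Why: Deprotonation of the N–H carbamate triggers E1cB loss of isopropyl isocyanate (trapped by Et2NH), and the ortho-silyl phenoxide is O-sulfonylated in the same flask, so the desilylation-prone phenol 18 is never isolated.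

Step 9
Reactants: 19 3,6-bis(methoxymethoxy)-2-(trimethylsilyl)phenyl trifluoromethanesulfonate; 7 (S)-1-(furan-3-yl)-4-methylpent-3-enyl tiglate
Product: 21 (S)-1-[5,8-bis(methoxymethoxy)-1,4-dihydro-1,4-epoxynaphthalen-2-yl]-4-methylpent-3-enyl tiglate (pair of bridgehead epimers; 1S,4R epimer drawn), via 3,6-bis(methoxymethoxy)benzyne 20 (not isolated)
Conditions: CsF, MeCN, rt (19 in slight excess, added slowly)
Reagents that add atoms: none
Why: Fluoride attacks silicon of 19 and the ortho triflate leaves (1,2-elimination), releasing aryne 20 slowly at neutral pH; 20 then adds across furan C2 and C5 of 7 in a concerted, suprafacial [4+2] cycloaddition, the known aryne–furan Diels–Alder route from 3,6-dialkoxybenzynes to 1,4-epoxy-1,4-dihydronaphthalenes. Ring B is closed as a six-membered carbocycle by intermolecular [4+2] annulation, C1–C8a and C4–C4a forming in the same event while the furan oxygen stays as the 1,4-bridge. The two new bridgehead centres are fixed only relative to each other by the concerted mechanism; the remote carbinol centre exerts no facial control, so both bridgehead epimers of 21 are expected, which is harmless because both centres vanish on aromatisation. No regiocontrol is needed because the aryne is symmetric and either orientation gives the same adduct. The selectivity that is needed is chemoselectivity for the furan over an ene reaction with the prenyl alkene or addition to the tiglate; it rests on the much faster capture of arynes by electron-rich furan dienes and on slow aryne release, and the conditions should leave the ester, the acetals and the C1′–O bond untouched.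

Step 10
Reactants: 21 (S)-1-[5,8-bis(methoxymethoxy)-1,4-dihydro-1,4-epoxynaphthalen-2-yl]-4-methylpent-3-enyl tiglate (pair of bridgehead epimers)
Product: 25 (S)-1-[5,8-bis(methoxymethoxy)-1,4-dioxo-1,4-dihydronaphthalen-2-yl]-4-methylpent-3-enyl tiglate, via naphthol 22 (not isolated), via regioisomeric naphthol 23 (not isolated), via naphthalene-1,4-diol 24 (not isolated)
Conditions: [Rh(CO)2Cl]2 (cat.), ClCH2CH2Cl, 50 °C; solvent exchange; PhI(OCOCF3)2 (2 equiv), MeCN–H2O, 0 °C
Reagents that add atoms: water, O
Why: Monovalent rhodium inserts into a strained bridgehead C–O bond and β-hydride elimination with tautomerisation gives a 1-naphthol (known isomerisation of oxabenzonorbornadienes), and the trivalent iodine reagent then oxidises the para-unsubstituted naphthol with water as oxygen source to the 1,4-quinone, so that both epimers of 21 and both naphthols converge on 25 while the MOM-capped ring A is left alone.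

Step 11
Reactants: 25 (S)-1-[5,8-bis(methoxymethoxy)-1,4-dioxo-1,4-dihydronaphthalen-2-yl]-4-methylpent-3-enyl tiglate
Product: 26 (S)-1-(5,8-dihydroxy-1,4-dioxo-1,4-dihydronaphthalen-2-yl)-4-methylpent-3-enyl tiglate
Conditions: MgBr2·OEt2, Et2O–CH2Cl2, 0 °C → rt; pH 7 buffer
Reagents that add atoms: none
Why: Chelation-assisted acetal cleavage should work because the magnesium of MgBr2 binds each peri quinone carbonyl together with the neighbouring acetal oxygen, so only the two aryl MOM ethers are activated while the tiglate, the prenyl alkene and the C1′–O bond stay intact.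

**Compound list**

1 | 3-furaldehyde | O=Cc1ccoc1 | starting material
2 | (S)-1-(furan-3-yl)but-3-enyl diisopinocampheylborinate (isopinocampheyl groups of the (+)-α-pinene series) | C=CC[C@H](OB([C@@H]1C[C@@H]2C[C@H]([C@H]1C)C2(C)C)[C@@H]1C[C@@H]2C[C@H]([C@H]1C)C2(C)C)c1ccoc1 | intermediate
3 | (S)-1-(furan-3-yl)but-3-en-1-ol | O[C@@H](CC=C)c1ccoc1 | intermediate
4 | 2-methylbut-2-ene | CC=C(C)C | starting material
5 | (S)-1-(furan-3-yl)-4-methylpent-3-en-1-ol | O[C@@H](CC=C(C)C)c1ccoc1 | intermediate
6 | tiglic acid, (E)-2-methylbut-2-enoic acid | C/C=C(\C)C(=O)O | starting material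
7 | (S)-1-(furan-3-yl)-4-methylpent-3-enyl tiglate | C/C=C(\C)C(=O)O[C@@H](CC=C(C)C)c1ccoc1 | intermediate
8 | hydroquinone | Oc1ccc(O)cc1 | starting material
9 | 1,4-bis(methoxymethoxy)benzene | COCOc1ccc(OCOC)cc1 | intermediate
10 | [2,5-bis(methoxymethoxy)phenyl]lithium | [Li]c1cc(OCOC)ccc1OCOC | intermediate
11 | dimethyl [2,5-bis(methoxymethoxy)phenyl]boronate | COB(OC)c1cc(OCOC)ccc1OCOC | intermediate
12 | 2,5-bis(methoxymethoxy)phenol | Oc1cc(OCOC)ccc1OCOC | intermediate
13 | 2,5-bis(methoxymethoxy)phenyl N-isopropylcarbamate | CC(C)NC(=O)Oc1cc(OCOC)ccc1OCOC | intermediate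
14 | 2,5-bis(methoxymethoxy)phenyl N-(tert-butyldimethylsilyl)-N-isopropylcarbamate | CC(C)N(C(=O)Oc1cc(OCOC)ccc1OCOC)[Si](C)(C)C(C)(C)C | intermediate
15 | [2-{[(tert-butyldimethylsilyl)(isopropyl)carbamoyl]oxy}-3,6-bis(methoxymethoxy)phenyl]lithium | CC(C)N(C(=O)Oc1c([Li])c(OCOC)ccc1OCOC)[Si](C)(C)C(C)(C)C | intermediate
16 | 3,6-bis(methoxymethoxy)-2-(trimethylsilyl)phenyl N-(tert-butyldimethylsilyl)-N-isopropylcarbamate | CC(C)N(C(=O)Oc1c([Si](C)(C)C)c(OCOC)ccc1OCOC)[Si](C)(C)C(C)(C)C | intermediate
17 | 3,6-bis(methoxymethoxy)-2-(trimethylsilyl)phenyl N-isopropylcarbamate | CC(C)NC(=O)Oc1c([Si](C)(C)C)c(OCOC)ccc1OCOC | intermediate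
18 | 3,6-bis(methoxymethoxy)-2-(trimethylsilyl)phenol (present as its DBU-H phenoxide) | Oc1c([Si](C)(C)C)c(OCOC)ccc1OCOC | intermediate
19 | 3,6-bis(methoxymethoxy)-2-(trimethylsilyl)phenyl trifluoromethanesulfonate | COCOc1ccc(OCOC)c(OS(=O)(=O)C(F)(F)F)c1[Si](C)(C)C | intermediate
20 | 3,6-bis(methoxymethoxy)benzyne | COCOC1=CC=C(OCOC)C#C1 | intermediate
21 | (S)-1-[5,8-bis(methoxymethoxy)-1,4-dihydro-1,4-epoxynaphthalen-2-yl]-4-methylpent-3-enyl tiglate, pair of bridgehead epimers, (1S,4R) epimer drawn, (1R,4S) epimer formed alongside | C/C=C(\C)C(=O)O[C@@H](CC=C(C)C)C1=C[C@H]2O[C@@H]1c3c(OCOC)ccc(OCOC)c23 | intermediate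
22 | (S)-1-[1-hydroxy-5,8-bis(methoxymethoxy)naphthalen-2-yl]-4-methylpent-3-enyl tiglate | C/C=C(\C)C(=O)O[C@@H](CC=C(C)C)c1ccc2c(OCOC)ccc(OCOC)c2c1O | intermediate
23 | (S)-1-[4-hydroxy-5,8-bis(methoxymethoxy)naphthalen-2-yl]-4-methylpent-3-enyl tiglate | C/C=C(\C)C(=O)O[C@@H](CC=C(C)C)c1cc(O)c2c(OCOC)ccc(OCOC)c2c1 | intermediate
24 | (S)-1-[1,4-dihydroxy-5,8-bis(methoxymethoxy)naphthalen-2-yl]-4-methylpent-3-enyl tiglate | C/C=C(\C)C(=O)O[C@@H](CC=C(C)C)c1cc(O)c2c(OCOC)ccc(OCOC)c2c1O | intermediate
25 | (S)-1-[5,8-bis(methoxymethoxy)-1,4-dioxo-1,4-dihydronaphthalen-2-yl]-4-methylpent-3-enyl tiglate | C/C=C(\C)C(=O)O[C@@H](CC=C(C)C)C1=CC(=O)c2c(OCOC)ccc(OCOC)c2C1=O | intermediate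
26 | (S)-1-(5,8-dihydroxy-1,4-dioxo-1,4-dihydronaphthalen-2-yl)-4-methylpent-3-enyl tiglate (CNP0373203.1) | C/C=C(\C)C(=O)O[C@@H](CC=C(C)C)C1=CC(=O)c2c(O)ccc(O)c2C1=O | target

**Summary**

Total step count: 11 (steps 1–3 make the furan 7, steps 4–8 make the aryne precursor 19, steps 9–11 join them and finish).
Longest linear sequence: 8 steps (steps 4–11, from hydroquinone 8).

**Steps most likely to fail**

Step 10. Once the bridge opens, naphthol 22 has its hydroxyl ortho to the ester-bearing carbon, so tiglate may be expelled (ortho-quinone methide formation) or shift to the naphthol oxygen. The rhodium catalyst may also ionise the allylic C–O bond of the ester, or the oxidant may attack ring A or the prenyl alkene.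

The fallback carries the carbinol oxygen as a silyl ether through cycloaddition, ring opening and oxidation, and brings in the tiglate afterwards. It sets out from alcohol 5 and comes back to the route at 25. Silylation of 5 (TBSCl, imidazole, DMF) should give (S)-tert-butyl{[1-(furan-3-yl)-4-methylpent-3-enyl]oxy}dimethylsilane F1. Cycloaddition of F1 with the aryne from 19 (CsF, MeCN) should give the silyloxy cycloadduct F2 as its pair of bridgehead epimers. Treatment with [Rh(CO)2Cl]2 and then PhI(OCOCF3)2, as in step 10, should lead through silyloxy naphthol F3, regioisomeric silyloxy naphthol F4 and silyloxy naphthalene-1,4-diol F5 to silyloxy quinone F6. HF·pyridine in THF at 0 °C should then free carbinol quinone F7, and Steglich esterification of F7 with tiglic acid 6 (DCC, DMAP, CH2Cl2) should give 25.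

Step 11. When the first peri hydroxyl is freed, the naphthazarin tautomer makes C1′ a benzylic position on an electron-rich ring. Lewis-acid ionisation of the C1′–O bond (loss of tiglate, elimination or loss of configuration) could then compete with acetal cleavage.

The fallback unveils the naphthazarin before the ester is present. It sets out from alcohol 5, passes through F1 to F6 to carbinol quinone F7 as described for step 10, and arrives at the target 26. MgBr2·OEt2, used as in step 11, acts on the free carbinol F7, which cannot ionise as an ester can, and should give alkannin F8. Steglich acylation with tiglic acid 6 (DCC, DMAP, CH2Cl2) should then esterify only the side-chain hydroxyl of F8, because the two peri hydroxyls are locked in hydrogen bonds to the quinone carbonyls, and give 26.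

Step 9. The aryne may be consumed by an ene reaction with the trisubstituted prenyl alkene, or by oligomerisation if capture by the furan is slow.

The fallback postpones the cross-metathesis so that the furan carries only a terminal alkene during the cycloaddition. It sets out from alcohol 3 and comes back to the route at 25. Steglich esterification of 3 with 6 should give (S)-1-(furan-3-yl)but-3-enyl tiglate F9. Cycloaddition of F9 with the aryne from 19 (CsF, MeCN) should give the allyl cycloadduct F10 as its pair of bridgehead epimers. Ring opening and oxidation, as in step 10, should pass through allyl naphthol F11, regioisomeric allyl naphthol F12 and allyl naphthalene-1,4-diol F13 to allyl quinone F14. Cross-metathesis of F14 with 2-methylbut-2-ene 4 (second-generation Grubbs catalyst, CH2Cl2, 40 °C; the electron-poor quinone and tiglate alkenes should not engage the ruthenium carbene) should give 25.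

Further compounds

F1 | step 10 | (S)-tert-butyl{[1-(furan-3-yl)-4-methylpent-3-enyl]oxy}dimethylsilane | CC(C)(C)[Si](C)(C)O[C@@H](CC=C(C)C)c1ccoc1
F2 | step 10 | 2-[(S)-1-(tert-butyldimethylsilyloxy)-4-methylpent-3-enyl]-5,8-bis(methoxymethoxy)-1,4-dihydro-1,4-epoxynaphthalene, pair of bridgehead epimers, (1S,4R) epimer drawn | CC(C)(C)[Si](C)(C)O[C@@H](CC=C(C)C)C1=C[C@H]2O[C@@H]1c3c(OCOC)ccc(OCOC)c23
F3 | step 10 | 2-[(S)-1-(tert-butyldimethylsilyloxy)-4-methylpent-3-enyl]-5,8-bis(methoxymethoxy)naphthalen-1-ol | CC(C)(C)[Si](C)(C)O[C@@H](CC=C(C)C)c1ccc2c(OCOC)ccc(OCOC)c2c1O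
F4 | step 10 | 3-[(S)-1-(tert-butyldimethylsilyloxy)-4-methylpent-3-enyl]-5,8-bis(methoxymethoxy)naphthalen-1-ol | CC(C)(C)[Si](C)(C)O[C@@H](CC=C(C)C)c1cc(O)c2c(OCOC)ccc(OCOC)c2c1
F5 | step 10 | 2-[(S)-1-(tert-butyldimethylsilyloxy)-4-methylpent-3-enyl]-5,8-bis(methoxymethoxy)naphthalene-1,4-diol | CC(C)(C)[Si](C)(C)O[C@@H](CC=C(C)C)c1cc(O)c2c(OCOC)ccc(OCOC)c2c1O
F6 | step 10 | 2-[(S)-1-(tert-butyldimethylsilyloxy)-4-methylpent-3-enyl]-5,8-bis(methoxymethoxy)naphthalene-1,4-dione | CC(C)(C)[Si](C)(C)O[C@@H](CC=C(C)C)C1=CC(=O)c2c(OCOC)ccc(OCOC)c2C1=O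
F7 | step 10 | 2-[(S)-1-hydroxy-4-methylpent-3-enyl]-5,8-bis(methoxymethoxy)naphthalene-1,4-dione | O[C@@H](CC=C(C)C)C1=CC(=O)c2c(OCOC)ccc(OCOC)c2C1=O
F8 | step 11 | alkannin, 5,8-dihydroxy-2-[(S)-1-hydroxy-4-methylpent-3-enyl]naphthalene-1,4-dione | O[C@@H](CC=C(C)C)C1=CC(=O)c2c(O)ccc(O)c2C1=O
F9 | step 9 | (S)-1-(furan-3-yl)but-3-enyl tiglate | C/C=C(\C)C(=O)O[C@@H](CC=C)c1ccoc1
F10 | step 9 | (S)-1-[5,8-bis(methoxymethoxy)-1,4-dihydro-1,4-epoxynaphthalen-2-yl]but-3-enyl tiglate, pair of bridgehead epimers, (1S,4R) epimer drawn | C/C=C(\C)C(=O)O[C@@H](CC=C)C1=C[C@H]2O[C@@H]1c3c(OCOC)ccc(OCOC)c23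
F11 | step 9 | (S)-1-[1-hydroxy-5,8-bis(methoxymethoxy)naphthalen-2-yl]but-3-enyl tiglate | C/C=C(\C)C(=O)O[C@@H](CC=C)c1ccc2c(OCOC)ccc(OCOC)c2c1O
F12 | step 9 | (S)-1-[4-hydroxy-5,8-bis(methoxymethoxy)naphthalen-2-yl]but-3-enyl tiglate | C/C=C(\C)C(=O)O[C@@H](CC=C)c1cc(O)c2c(OCOC)ccc(OCOC)c2c1
F13 | step 9 | (S)-1-[1,4-dihydroxy-5,8-bis(methoxymethoxy)naphthalen-2-yl]but-3-enyl tiglate | C/C=C(\C)C(=O)O[C@@H](CC=C)c1cc(O)c2c(OCOC)ccc(OCOC)c2c1O
F14 | step 9 | (S)-1-[5,8-bis(methoxymethoxy)-1,4-dioxo-1,4-dihydronaphthalen-2-yl]but-3-enyl tiglate | C/C=C(\C)C(=O)O[C@@H](CC=C)C1=CC(=O)c2c(OCOC)ccc(OCOC)c2C1=O
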